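## Retrosynthetic overview

1. Target ⇐ global deprotection ⇐ 19-membered carbocycle closed last by an intramolecular Stille coupling (central bond of the E,E-diene) ⇐ seco-diketone made by adding the lithiated west methyl tetronate 16 to the east lactol 38, then oxidation and equilibration.
2. West 16 ⇐ mirror-symmetric spiro(methyl tetronate)cyclohexadienone 7 by a catalytic desymmetrizing conjugate propargylation (key step; sets the spiro carbon and its CH neighbour), then axial enolate methylation, hydrostannation and enol-triflate methylation; 7 ⇐ 4-methoxyphenol by oxidative dearomatization and propiolate spiro-annulation.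
3. East 38 ⇐ thiol–ene closure of the thiolane onto dihydropyran lactol 36 ⇐ organocatalytic Michael/hemiacetalization of keto ester 32 with 3-(acetylthio)propanal.
4. 32 ⇐ Wittig, Negishi and hydrozirconation chain assembly from (S)-epichlorohydrin, an E-silylvinyl Grignard reagent, acetylide and the Roche-ester-derived bromide 26.
5. Ring order: butenolide and cyclohexadienone (spiro) → cyclohexene; dihydropyran → bridged thiolane; macrocycle last.

Assumption: the sense of induction of the two chiral catalysts (steps 3 and 16) follows the models stated there; if either is reversed, the mirror-image catalyst is used.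

Locants: west compounds use 1-oxaspiro[4.5]decane numbering; the thiolane is S1, C2 (keto ester arm), C3 (side chain), C4 (acyl arm), C5.

## Route

Step 1
Reactants: 1 4-methoxyphenol
Product: 2 4,4-dimethoxycyclohexa-2,5-dien-1-one
Conditions: PhI(OAc)2, MeOH, 0 °C
Reagents that add atoms: methanol (CO)
Why: Oxidative dearomatization of a p-alkoxyphenol by a hypervalent iodine reagent, the phenoxenium ion being trapped by methanol at the para carbon to give the quinone monoketal; no stereocentre is formed.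

Step 2
Reactants: 2 4,4-dimethoxycyclohexa-2,5-dien-1-one; 3 methyl propiolate
Product: 7 4-methoxy-1-oxaspiro[4.5]deca-3,6,9-triene-2,8-dione, via lithium methyl propiolate 4 (not isolated), via lithium propargylic alkoxide 5 (not isolated), via spirotetronate dimethyl ketal 6 (not isolated)
Conditions: LiHMDS, THF, −78 °C; then NaOMe (1.5 equiv), MeOH, −78 → 20 °C; then 1 M HCl, 0 °C
Reagents that add atoms: sodium methoxide (C[O-].[Na+]); water (O)
Why: 1,2-addition of the lithium acetylide to the dienone carbonyl, methoxide conjugate addition to the ynoate with lactonization (Yoshii-type spirotetronate formation) and mild ketal hydrolysis give the mirror-symmetric dienone whose spiro carbon is still prochiral.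

Step 3 (key step)
Reactants: 7 4-methoxy-1-oxaspiro[4.5]deca-3,6,9-triene-2,8-dione; 8 allenyltributylstannane
Product: 10 (5R,10R)-4-methoxy-10-(prop-2-yn-1-yl)-1-oxaspiro[4.5]deca-3,6-diene-2,8-dione, via tributylstannyl dienolate 9 (not isolated)
Conditions: (S)-B-(o-tolyl)oxazaborolidine from (S)-diphenylprolinol (20 mol %) activated by AlBr3 (20 mol %), CH2Cl2, −78 °C; 1 M HCl work-up
Reagents that add atoms: none
Why: Proposed new method: the cationic oxazaborolidine–AlBr3 Lewis acid binds the dienone carbonyl and the allenylstannane adds SE2′ to a β-carbon (conjugate propargylation), the closest known reactions being the TiCl4-mediated conjugate addition of allenylstannanes to enones and oxazaborolidinium-catalysed enantioselective Mukaiyama–Michael additions to cyclohexenones; the in-plane methoxy arm of the butenolide blocks one face so attack is syn to the lactone oxygen at either β-carbon, the catalyst therefore only has to choose between the two enantiotopic enone halves, and C10 and the spiro carbon C5 are set together.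

Step 4
Reactants: 10 (5R,10R)-4-methoxy-10-(prop-2-yn-1-yl)-1-oxaspiro[4.5]deca-3,6-diene-2,8-dione
Product: 12 (5S,6R,9R)-4-methoxy-9-methyl-6-(prop-2-yn-1-yl)-1-oxaspiro[4.5]dec-3-ene-2,8-dione, via lithium enolate 11 (not isolated)
Conditions: LiBH(s-Bu)3, THF, −78 °C; then MeI, HMPA, −78 → −30 °C
Reagents that add atoms: iodomethane (CI)
Why: Reductive alkylation: 1,4-reduction gives the regiodefined enolate, which is methylated axially on the face of the small pseudoaxial lactone oxygen (stereoelectronic axial alkylation, the other face carrying the methoxy arm), placing the C9 methyl cis to that oxygen; the selectivity may be modest and the C9 epimer is separable.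

Step 5
Reactants: 12 (5S,6R,9R)-4-methoxy-9-methyl-6-(prop-2-yn-1-yl)-1-oxaspiro[4.5]dec-3-ene-2,8-dione
Product: 13 (5S,6R,9R)-4-methoxy-9-methyl-6-[(2E)-3-(tributylstannyl)prop-2-en-1-yl]-1-oxaspiro[4.5]dec-3-ene-2,8-dione
Conditions: Bu3SnH, Pd2(dba)3 (1 mol %), Cy3P·HBF4, i-Pr2NEt, CH2Cl2, 0 °C
Reagents that add atoms: tributyltin hydride (CCCC[SnH](CCCC)CCCC)
Why: Palladium-catalysed syn-hydrostannation of the terminal alkyne with a bulky phosphine puts tin on the terminal carbon and gives the E-alkenylstannane; ketone and lactone are inert.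

Step 6
Reactants: 13 (5S,6R,9R)-4-methoxy-9-methyl-6-[(2E)-3-(tributylstannyl)prop-2-en-1-yl]-1-oxaspiro[4.5]dec-3-ene-2,8-dione
Product: 15 (5S,6R,9R)-4-methoxy-9-methyl-2-oxo-6-[(2E)-3-(tributylstannyl)prop-2-en-1-yl]-1-oxaspiro[4.5]deca-3,7-dien-8-yl trifluoromethanesulfonate, via lithium C7 enolate 14 (not isolated)
Conditions: LDA (1.1 equiv), THF, −78 °C; then PhNTf2, −78 → 0 °C; NH4Cl work-up
Reagents that add atoms: N-phenylbis(trifluoromethanesulfonimide) (O=S(=O)(N(c1ccccc1)S(=O)(=O)C(F)(F)F)C(F)(F)F)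
Why: Kinetic enol triflate formation: only the C7 methylene is deprotonated because the C9 hydrogen is equatorial (axial methyl) and cannot align with the carbonyl, so the double bond is fixed at C7=C8 and C9 is not epimerized.

Step 7
Reactants: 15 (5S,6R,9R)-4-methoxy-9-methyl-2-oxo-6-[(2E)-3-(tributylstannyl)prop-2-en-1-yl]-1-oxaspiro[4.5]deca-3,7-dien-8-yl trifluoromethanesulfonate
Product: 16 (5S,6R,9R)-4-methoxy-8,9-dimethyl-6-[(2E)-3-(tributylstannyl)prop-2-en-1-yl]-1-oxaspiro[4.5]deca-3,7-dien-2-one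
Conditions: MeMgBr (2 equiv), Fe(acac)3 (5 mol %), THF/NMP, −30 °C, 15 min
Reagents that add atoms: methylmagnesium bromide (C[Mg]Br)
Why: Iron-catalysed Kumada-type coupling of the alkenyl triflate is complete within minutes at −30 °C, installs the ring methyl on the fixed C7=C8 bond and leaves the vinylogous lactone and the alkenylstannane untouched.

Step 8
Reactants: 17 (S)-epichlorohydrin; 18 (E)-(2-bromoethenyl)trimethylsilane
Product: 20 (2S,4E)-1-chloro-5-(trimethylsilyl)pent-4-en-2-ol, via (E)-2-(trimethylsilyl)ethenylmagnesium bromide 19 (not isolated)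
Conditions: Mg, THF, 50 °C; then CuBr·SMe2 (10 mol %), 17, THF, −40 → −10 °C; NH4Cl work-up
Reagents that add atoms: none
Why: Copper-catalysed Grignard opening of the epoxide at its terminal carbon (SN2) does not touch the stereocentre and transfers the E-alkenylsilane with retention.

Step 9
Reactants: 20 (2S,4E)-1-chloro-5-(trimethylsilyl)pent-4-en-2-ol
Product: 22 (4S,6E)-7-(trimethylsilyl)hept-6-en-1-yn-4-ol, via (S)-silylallyl oxirane 21 (not isolated)
Conditions: LiC≡CH·H2NCH2CH2NH2 (3 equiv), DMSO, 5 → 20 °C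
Reagents that add atoms: lithium acetylide–ethylenediamine complex ([Li]C#C.NCCN)
Why: The alkoxide closes to the epoxide (intramolecular Williamson reaction), which the acetylide opens at the terminal carbon; the C–O bond of the stereocentre is never broken, so the configuration is retained.

Step 10
Reactants: 22 (4S,6E)-7-(trimethylsilyl)hept-6-en-1-yn-4-ol
Product: 23 triethyl{[(4S,6E)-7-(trimethylsilyl)hept-6-en-1-yn-4-yl]oxy}silane
Conditions: Et3SiCl, imidazole, CH2Cl2, 0 °C
Reagents that add atoms: chlorotriethylsilane (CC[Si](Cl)(CC)CC)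
Why: Silylation of the secondary alcohol protects it through the organometallic and oxidation steps.

Step 11
Reactants: 23 triethyl{[(4S,6E)-7-(trimethylsilyl)hept-6-en-1-yn-4-yl]oxy}silane
Product: 25 triethyl{[(1E,4S,6E)-1-iodo-7-(trimethylsilyl)hepta-1,6-dien-4-yl]oxy}silane, via E-alkenylzirconocene chloride 24 (not isolated)
Conditions: Cp2Zr(H)Cl (1.3 equiv), THF, 20 °C; then I2, 0 °C
Reagents that add atoms: iodine (II)
Why: Hydrozirconation adds syn with zirconium on the terminal carbon and iodinolysis with retention gives the E-alkenyl iodide; the hindered alkenylsilane does not react.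

Step 12
Reactants: 25 triethyl{[(1E,4S,6E)-1-iodo-7-(trimethylsilyl)hepta-1,6-dien-4-yl]oxy}silane; 26 methyl (2R)-3-bromo-2-methylpropanoate
Product: 28 methyl (2S,4E,7R,9E)-2-methyl-7-[(triethylsilyl)oxy]-10-(trimethylsilyl)deca-4,9-dienoate, via (2R)-3-methoxy-2-methyl-3-oxopropylzinc bromide 27 (not isolated)
Conditions: 26, Zn, I2 (5 mol %), DMA, 70 °C; then 25, Pd(PPh3)4 (5 mol %), THF, 40 °C
Reagents that add atoms: none
Why: Negishi sp3–sp2 coupling of the ester-bearing alkylzinc with the alkenyl iodide proceeds with retention of the E geometry; the methyl stereocentre comes from the chiral pool and the alkenylsilane is inert to palladium.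

Step 13
Reactants: 28 methyl (2S,4E,7R,9E)-2-methyl-7-[(triethylsilyl)oxy]-10-(trimethylsilyl)deca-4,9-dienoate
Product: 29 methyl (2S,4E,7R,9E)-10-iodo-2-methyl-7-[(triethylsilyl)oxy]deca-4,9-dienoate
Conditions: NIS (1.1 equiv), 2,6-lutidine, (CF3)2CHOH, 0 °C
Reagents that add atoms: N-iodosuccinimide (O=C1CCC(=O)N1I)
Why: Electrophilic ipso-iododesilylation through the β-silyl cation is much faster than iodination of the isolated alkene and retains the E geometry.

Step 14
Reactants: 29 methyl (2S,4E,7R,9E)-10-iodo-2-methyl-7-[(triethylsilyl)oxy]deca-4,9-dienoate; 30 ethyl 2-oxo-3-(triphenylphosphoranylidene)propanoate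
Product: 32 ethyl (3E,5S,7E,10R,12E)-13-iodo-5-methyl-2-oxo-10-[(triethylsilyl)oxy]trideca-3,7,12-trienoate, via (2S)-2-methyl aldehyde 31 (not isolated)
Conditions: i-Bu2AlH (1.05 equiv), CH2Cl2, −78 °C; MeOH, Rochelle salt; crude aldehyde, 30, toluene, 50 °C
Reagents that add atoms: none
Why: Partial ester reduction through the tetrahedral aluminium hemiacetal and immediate Wittig reaction with the stabilised keto ylide give the E-β,γ-unsaturated α-keto ester without epimerizing the α-methyl aldehyde.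

Step 15
Reactants: 33 acrolein; 34 thioacetic acid
Product: 35 S-(3-oxopropyl) ethanethioate
Conditions: Et3N (1 mol %), CH2Cl2, 0 °C
Reagents that add atoms: none
Why: Sulfa-Michael addition of the thioacid to the enal.

Step 16
Reactants: 32 ethyl (3E,5S,7E,10R,12E)-13-iodo-5-methyl-2-oxo-10-[(triethylsilyl)oxy]trideca-3,7,12-trienoate; 35 S-(3-oxopropyl) ethanethioate
Product: 36 ethyl (3S,4R)-3-[(acetylsulfanyl)methyl]-2-hydroxy-4-[(2S,4E,7R,9E)-10-iodo-7-(triethylsilyloxy)deca-4,9-dien-2-yl]-3,4-dihydro-2H-pyran-6-carboxylate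
Conditions: (R)-2-[diphenyl(trimethylsilyloxy)methyl]pyrrolidine (10 mol %), PhCO2H (10 mol %), CH2Cl2, 0 → 20 °C
Reagents that add atoms: none
Why: Enamine-catalysed Michael addition of the aldehyde to the β,γ-unsaturated α-keto ester followed by hemiacetalization (formal inverse-electron-demand hetero-Diels–Alder reaction); the diarylprolinol ether shields one enamine face and sets pyran C4 (the future thiolane C3) under catalyst control, while the syn-formed C3 centre is corrected in step 19.

Step 17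
Reactants: 36 ethyl (3S,4R)-3-[(acetylsulfanyl)methyl]-2-hydroxy-4-[(2S,4E,7R,9E)-10-iodo-7-(triethylsilyloxy)deca-4,9-dien-2-yl]-3,4-dihydro-2H-pyran-6-carboxylate
Product: 38 ethyl (1S,5R,8S)-2-hydroxy-8-[(2S,4E,7R,9E)-10-iodo-7-(triethylsilyloxy)deca-4,9-dien-2-yl]-3-oxa-6-thiabicyclo[3.2.1]octane-4-carboxylate, via free thiol 37 (not isolated)
Conditions: NaOEt (1.05 equiv), EtOH, −20 °C; AcOH; then degassed EtOAc (0.01 M), 2,2-dimethoxy-2-phenylacetophenone (10 mol %), hν 365 nm, 20 °C
Reagents that add atoms: none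
Why: Intramolecular thiol–ene reaction: the thiyl radical adds 5-exo to the enol-ether carbon of the glycal-type ester, the captodative radical takes hydrogen from thiol, and the tether forces the new C–S bond cis to the CH2S arm, giving the bridged thiolane with C2 and C4 (thiolane) still cis to the side chain.

Step 18
Reactants: 16 (5S,6R,9R)-4-methoxy-8,9-dimethyl-6-[(2E)-3-(tributylstannyl)prop-2-en-1-yl]-1-oxaspiro[4.5]deca-3,7-dien-2-one; 38 ethyl (1S,5R,8S)-2-hydroxy-8-[(2S,4E,7R,9E)-10-iodo-7-(triethylsilyloxy)deca-4,9-dien-2-yl]-3-oxa-6-thiabicyclo[3.2.1]octane-4-carboxylate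
Product: 41 seco diol (tetronate C3–CH(OH)–thiolane C4 adduct carrying the 2-hydroxy ester on thiolane C2), via 3-lithio tetronate 39 (not isolated), via lithium lactolate 40 (not isolated)
Conditions: 16, LDA, THF, −78 °C; 38, LiHMDS (1.0 equiv), THF, −78 °C; combine, −78 → −40 °C; NH4Cl work-up
Reagents that add atoms: none
Why: The vinylic C3 anion of the methyl tetronate adds 1,2 to the aldehyde released from the lithium lactolate, which simultaneously frees the 2-hydroxy ester; both new carbinol centres are removed in the next step.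

Step 19
Reactants: 41 seco diol
Product: 43 all-trans seco diketone (3-acyl methyl tetronate and thiolane α-keto ester), via all-cis diketone 42 (not isolated)
Conditions: Dess–Martin periodinane (3 equiv), NaHCO3, CH2Cl2, 0 → 20 °C; Na2S2O3 wash; then DBU (0.3 equiv), CH2Cl2, 20 °C
Reagents that add atoms: none
Why: Dess–Martin oxidation turns both secondary alcohols into ketones, and DBU then equilibrates the two α-carbonyl thiolane centres (C2 through the keto ester enol, C4 through the ketone enolate or reversible E1cB and 5-endo sulfa-Michael reclosure) to the thermodynamically favoured all-trans ring, with the non-enolizable C3 as anchor.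

Step 20
Reactants: 43 all-trans seco diketone
Product: 44 protected macrocycle (11-O-triethylsilyl ether, tetronate O-methyl ether and ethyl ester of the target)
Conditions: Pd2(dba)3 (10 mol %), AsPh3 (40 mol %), i-Pr2NEt, DMF/THF, 1 mM, 20 → 40 °C
Reagents that add atoms: none
Why: Intramolecular Stille coupling under high dilution joins the E-alkenylstannane and E-alkenyl iodide with retention, forming the E,E-diene and the 19-membered ring.

Step 21
Reactants: 44 protected macrocycle
Product: 46 target CNP0224658.3, via 11-O-triethylsilyl target 45 (not isolated)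
Conditions: LiOH (aq., 6 equiv), THF, 0 → 20 °C; then 1 M HCl to pH 1, 20 °C
Reagents that add atoms: lithium hydroxide ([Li+].[OH-])
Why: Hydroxide hydrolyses the activated α-keto ester and replaces the vinylogous methyl ester of the 3-acyl tetronate by addition–elimination, the thiolane C2 centre staying at its thermodynamic configuration, and acidification cleaves the silyl ether.

## Compound list

1 | 4-methoxyphenol | COc1ccc(O)cc1 | starting material
2 | 4,4-dimethoxycyclohexa-2,5-dien-1-one | COC1(OC)C=CC(=O)C=C1 | intermediate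
3 | methyl propiolate | C#CC(=O)OC | starting material
4 | lithium methyl propiolate | [Li]C#CC(=O)OC | intermediate
5 | lithium alkoxide of methyl 3-(1-hydroxy-4,4-dimethoxycyclohexa-2,5-dien-1-yl)prop-2-ynoate | COC(=O)C#CC1(O[Li])C=CC(OC)(OC)C=C1 | intermediate
6 | 4,8,8-trimethoxy-1-oxaspiro[4.5]deca-3,6,9-trien-2-one | COC1=CC(=O)OC12C=CC(OC)(OC)C=C2 | intermediate
7 | 4-methoxy-1-oxaspiro[4.5]deca-3,6,9-triene-2,8-dione | COC1=CC(=O)OC12C=CC(=O)C=C2 | intermediate
8 | allenyltributylstannane | C=C=C[Sn](CCCC)(CCCC)CCCC | starting material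
9 | O-tributylstannyl dienolate of 10 | CCCC[Sn](CCCC)(CCCC)OC1=C[C@@H](CC#C)[C@]2(C=C1)OC(=O)C=C2OC | intermediate
10 | (5R,10R)-4-methoxy-10-(prop-2-yn-1-yl)-1-oxaspiro[4.5]deca-3,6-diene-2,8-dione | O=C1C[C@@H](CC#C)[C@]2(C=C1)OC(=O)C=C2OC | intermediate
11 | lithium C8=C9 enolate from 1,4-reduction of 10 | [Li]OC=1C[C@@H](CC#C)[C@]2(CC=1)OC(=O)C=C2OC | intermediate
12 | (5S,6R,9R)-4-methoxy-9-methyl-6-(prop-2-yn-1-yl)-1-oxaspiro[4.5]dec-3-ene-2,8-dione | O=C1C[C@@H](CC#C)[C@]2(C[C@H]1C)OC(=O)C=C2OC | intermediate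
13 | (5S,6R,9R)-4-methoxy-9-methyl-6-[(2E)-3-(tributylstannyl)prop-2-en-1-yl]-1-oxaspiro[4.5]dec-3-ene-2,8-dione | O=C1C[C@@H](C/C=C/[Sn](CCCC)(CCCC)CCCC)[C@]2(C[C@H]1C)OC(=O)C=C2OC | intermediate
14 | lithium C7=C8 enolate of 13 | [Li]OC1=C[C@@H](C/C=C/[Sn](CCCC)(CCCC)CCCC)[C@]2(C[C@H]1C)OC(=O)C=C2OC | intermediate
15 | (5S,6R,9R)-4-methoxy-9-methyl-2-oxo-6-[(2E)-3-(tributylstannyl)prop-2-en-1-yl]-1-oxaspiro[4.5]deca-3,7-dien-8-yl trifluoromethanesulfonate | FC(F)(F)S(=O)(=O)OC1=C[C@@H](C/C=C/[Sn](CCCC)(CCCC)CCCC)[C@]2(C[C@H]1C)OC(=O)C=C2OC | intermediate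
16 | (5S,6R,9R)-4-methoxy-8,9-dimethyl-6-[(2E)-3-(tributylstannyl)prop-2-en-1-yl]-1-oxaspiro[4.5]deca-3,7-dien-2-one | CC1=C[C@@H](C/C=C/[Sn](CCCC)(CCCC)CCCC)[C@]2(C[C@H]1C)OC(=O)C=C2OC | intermediate
17 | (S)-epichlorohydrin | ClC[C@@H]1CO1 | starting material
18 | (E)-(2-bromoethenyl)trimethylsilane | C[Si](C)(C)/C=C/Br | starting material
19 | (E)-2-(trimethylsilyl)ethenylmagnesium bromide | C[Si](C)(C)/C=C/[Mg]Br | intermediate
20 | (2S,4E)-1-chloro-5-(trimethylsilyl)pent-4-en-2-ol | C[Si](C)(C)/C=C/C[C@H](O)CCl | intermediate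
21 | trimethyl{(1E)-3-[(2S)-oxiran-2-yl]prop-1-en-1-yl}silane | C[Si](C)(C)/C=C/C[C@H]1CO1 | intermediate
22 | (4S,6E)-7-(trimethylsilyl)hept-6-en-1-yn-4-ol | C[Si](C)(C)/C=C/C[C@H](O)CC#C | intermediate
23 | triethyl{[(4S,6E)-7-(trimethylsilyl)hept-6-en-1-yn-4-yl]oxy}silane | C[Si](C)(C)/C=C/C[C@H](O[Si](CC)(CC)CC)CC#C | intermediate
24 | E-alkenylzirconocene chloride from 23 | C[Si](C)(C)/C=C/C[C@H](O[Si](CC)(CC)CC)C/C=C/[Zr](Cl)(C1C=CC=C1)C1C=CC=C1 | intermediate
25 | triethyl{[(1E,4S,6E)-1-iodo-7-(trimethylsilyl)hepta-1,6-dien-4-yl]oxy}silane | C[Si](C)(C)/C=C/C[C@H](O[Si](CC)(CC)CC)C/C=C/I | intermediate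
26 | methyl (2R)-3-bromo-2-methylpropanoate | BrC[C@H](C)C(=O)OC | starting material
27 | (2R)-3-methoxy-2-methyl-3-oxopropylzinc bromide | Br[Zn]C[C@H](C)C(=O)OC | intermediate
28 | methyl (2S,4E,7R,9E)-2-methyl-7-[(triethylsilyl)oxy]-10-(trimethylsilyl)deca-4,9-dienoate | C[Si](C)(C)/C=C/C[C@H](O[Si](CC)(CC)CC)C/C=C/C[C@H](C)C(=O)OC | intermediate
29 | methyl (2S,4E,7R,9E)-10-iodo-2-methyl-7-[(triethylsilyl)oxy]deca-4,9-dienoate | I/C=C/C[C@H](O[Si](CC)(CC)CC)C/C=C/C[C@H](C)C(=O)OC | intermediate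
30 | ethyl 2-oxo-3-(triphenylphosphoranylidene)propanoate | CCOC(=O)C(=O)C=P(c1ccccc1)(c1ccccc1)c1ccccc1 | starting material
31 | (2S,4E,7R,9E)-10-iodo-2-methyl-7-[(triethylsilyl)oxy]deca-4,9-dienal | I/C=C/C[C@H](O[Si](CC)(CC)CC)C/C=C/C[C@H](C)C=O | intermediate
32 | ethyl (3E,5S,7E,10R,12E)-13-iodo-5-methyl-2-oxo-10-[(triethylsilyl)oxy]trideca-3,7,12-trienoate | I/C=C/C[C@H](O[Si](CC)(CC)CC)C/C=C/C[C@H](C)/C=C/C(=O)C(=O)OCC | intermediate
33 | acrolein | C=CC=O | starting material
34 | thioacetic acid | CC(=O)S | starting material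
35 | S-(3-oxopropyl) ethanethioate | CC(=O)SCCC=O | intermediate
36 | ethyl (3S,4R)-3-[(acetylsulfanyl)methyl]-2-hydroxy-4-[(2S,4E,7R,9E)-10-iodo-7-(triethylsilyloxy)deca-4,9-dien-2-yl]-3,4-dihydro-2H-pyran-6-carboxylate (anomer mixture) | CCOC(=O)C1=C[C@@H]([C@@H](C)C/C=C/C[C@@H](O[Si](CC)(CC)CC)C/C=C/I)[C@H](CSC(C)=O)C(O)O1 | intermediate
37 | free thiol of 36 (3-sulfanylmethyl lactol) | CCOC(=O)C1=C[C@@H]([C@@H](C)C/C=C/C[C@@H](O[Si](CC)(CC)CC)C/C=C/I)[C@H](CS)C(O)O1 | intermediate
38 | ethyl (1S,5R,8S)-2-hydroxy-8-[(2S,4E,7R,9E)-10-iodo-7-(triethylsilyloxy)deca-4,9-dien-2-yl]-3-oxa-6-thiabicyclo[3.2.1]octane-4-carboxylate (mixture at C2 and C4) | CCOC(=O)C1OC(O)[C@H]2CS[C@@H]1[C@H]2[C@@H](C)C/C=C/C[C@@H](O[Si](CC)(CC)CC)C/C=C/I | intermediate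
39 | 3-lithio derivative of 16 | CC1=C[C@@H](C/C=C/[Sn](CCCC)(CCCC)CCCC)[C@]2(C[C@H]1C)OC(=O)C([Li])=C2OC | intermediate
40 | lithium lactolate of 38 | CCOC(=O)C1OC(O[Li])[C@H]2CS[C@@H]1[C@H]2[C@@H](C)C/C=C/C[C@@H](O[Si](CC)(CC)CC)C/C=C/I | intermediate
41 | seco diol (carbinol epimers; thiolane substituents all cis) | CC1=C[C@@H](C/C=C/[Sn](CCCC)(CCCC)CCCC)[C@]2(C[C@H]1C)OC(=O)C(=C2OC)C(O)[C@H]3CS[C@@H](C(O)C(=O)OCC)[C@H]3[C@@H](C)C/C=C/C[C@@H](O[Si](CC)(CC)CC)C/C=C/I | intermediate
42 | all-cis seco diketone | CC1=C[C@@H](C/C=C/[Sn](CCCC)(CCCC)CCCC)[C@]2(C[C@H]1C)OC(=O)C(=C2OC)C(=O)[C@H]3CS[C@@H](C(=O)C(=O)OCC)[C@H]3[C@@H](C)C/C=C/C[C@@H](O[Si](CC)(CC)CC)C/C=C/I | intermediate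
43 | all-trans seco diketone | CC1=C[C@@H](C/C=C/[Sn](CCCC)(CCCC)CCCC)[C@]2(C[C@H]1C)OC(=O)C(=C2OC)C(=O)[C@@H]3CS[C@H](C(=O)C(=O)OCC)[C@H]3[C@@H](C)C/C=C/C[C@@H](O[Si](CC)(CC)CC)C/C=C/I | intermediate
44 | protected macrocycle (11-O-triethylsilyl, O-methyl tetronate, ethyl ester) | CC1=C[C@H]2C/C=C/C=C/C[C@H](O[Si](CC)(CC)CC)C/C=C/C[C@H](C)[C@@H]3[C@@H](C(=O)C(=O)OCC)SC[C@H]3C(=O)C3=C(OC)[C@@]2(C[C@H]1C)OC3=O | intermediate
45 | 11-O-triethylsilyl ether of the target | CC1=C[C@H]2C/C=C/C=C/C[C@H](O[Si](CC)(CC)CC)C/C=C/C[C@H](C)[C@@H]3[C@@H](C(=O)C(=O)O)SC[C@H]3C(=O)C3=C(O)[C@@]2(C[C@H]1C)OC3=O | intermediate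
46 | CNP0224658.3 | CC1=C[C@H]2C/C=C/C=C/C[C@H](O)C/C=C/C[C@H](C)[C@@H]3[C@@H](C(=O)C(=O)O)SC[C@H]3C(=O)C3=C(O)[C@@]2(C[C@H]1C)OC3=O | target

## Step count and risks

Total: 21 steps. Longest linear sequence: 13 steps (17 → 46 through steps 8–14 and 16–21); the west branch is 7 steps to 16.

The three steps most likely to fail:

Step 3 (new catalytic asymmetric conjugate propargylation; enantio- and diastereocontrol are unproven). The fallback sets out from 7 and comes back at 10. Thiophenol is added to one enone of 7 under a cinchona-squaramide catalyst (organocatalytic sulfa-Michael desymmetrization, a known reaction class for such dienones) to give the phenylthio enone F1. The remaining enone is then propargylated without a chiral catalyst (8, TiCl4, CH2Cl2, −78 °C, attack syn to the lactone oxygen) to give the thio propargyl diketone F2. Oxidation with mCPBA at −78 °C gives the β-keto sulfoxide F3, which on warming (CaCO3, toluene, 50 °C) loses benzenesulfenic acid and regenerates the enone, giving 10. The thiol acts as a traceless desymmetrizing group.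

Step 4 (face selectivity of the enolate methylation at C9). The fallback sets out from 10 and comes back at 12. If the methylation gives mainly the equatorial C9 epimer F4, the stereocentre is set by kinetic protonation instead. The crude ketone mixture is converted to the more substituted trimethylsilyl enol ether F5 (Me3SiCl, NaI, Et3N, MeCN). The lithium enolate is released with MeLi (2.1 equiv, THF, −78 °C) and protonated from the open equatorial side by 2,6-di-tert-butyl-4-methylphenol, which leaves the methyl group axial and gives 12.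

Step 18 (addition of the thermally sensitive lithio tetronate to an aldehyde that must first be released from a lithium lactolate). The fallback sets out from 38 and comes back at 42. Lactol 38 is oxidised to the bridged lactone F6 (Ag2CO3 on Celite, toluene, 80 °C). This lactone acylates the lithiated tetronate 39 at −78 °C (inverse addition) and gives the hydroxy ketone F7 with the acyl tetronate carbonyl already in place. Dess–Martin oxidation of the remaining 2-hydroxy ester gives 42, and the DBU equilibration of step 19 follows.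

Further compounds
F1 | step 3 | 4-methoxy-10-(phenylsulfanyl)-1-oxaspiro[4.5]deca-3,6-diene-2,8-dione (sulfur cis to the lactone oxygen) | O=C1C=C[C@]2([C@@H](Sc3ccccc3)C1)OC(=O)C=C2OC
F2 | step 3 | 4-methoxy-6-(phenylsulfanyl)-10-(prop-2-yn-1-yl)-1-oxaspiro[4.5]dec-3-ene-2,8-dione | O=C1C[C@@H](CC#C)[C@]2([C@@H](Sc3ccccc3)C1)OC(=O)C=C2OC
F3 | step 3 | 4-methoxy-6-(phenylsulfinyl)-10-(prop-2-yn-1-yl)-1-oxaspiro[4.5]dec-3-ene-2,8-dione | O=C1C[C@@H](CC#C)[C@]2([C@@H](S(=O)c3ccccc3)C1)OC(=O)C=C2OC
F4 | step 4 | (5S,6R,9S)-4-methoxy-9-methyl-6-(prop-2-yn-1-yl)-1-oxaspiro[4.5]dec-3-ene-2,8-dione | O=C1C[C@@H](CC#C)[C@]2(C[C@@H]1C)OC(=O)C=C2OC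
F5 | step 4 | (5S,6R)-4-methoxy-9-methyl-6-(prop-2-yn-1-yl)-8-[(trimethylsilyl)oxy]-1-oxaspiro[4.5]deca-3,8-dien-2-one | C[Si](C)(C)OC=1C[C@@H](CC#C)[C@]2(CC=1C)OC(=O)C=C2OC
F6 | step 18 | ethyl (1S,5R,8S)-8-[(2S,4E,7R,9E)-10-iodo-7-(triethylsilyloxy)deca-4,9-dien-2-yl]-2-oxo-3-oxa-6-thiabicyclo[3.2.1]octane-4-carboxylate | CCOC(=O)C1OC(=O)[C@H]2CS[C@@H]1[C@H]2[C@@H](C)C/C=C/C[C@@H](O[Si](CC)(CC)CC)C/C=C/I
F7 | step 18 | seco hydroxy ketone (acyl tetronate ketone in place; thiolane C2 still carrying the 2-hydroxy ester) | CC1=C[C@@H](C/C=C/[Sn](CCCC)(CCCC)CCCC)[C@]2(C[C@H]1C)OC(=O)C(=C2OC)C(=O)[C@H]3CS[C@@H](C(O)C(=O)OCC)[C@H]3[C@@H](C)C/C=C/C[C@@H](O[Si](CC)(CC)CC)C/C=C/I
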